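**Plan**

1. Retrosynthetic cuts: C11–C12 (aldol; joins core and side chain), C9=C10 of the seven-membered ring (RCM), the butenolide bonds C6–C7, C7–C8 and O6–C19 (C6 aldehyde + methyl propiolate + allylcopper), and C4–C5 of the five-membered ring (aldol ring contraction of ozonised cis-carveol).
2. Forward order: five-membered ring from (S)-carvone → C6/C7 γ-lactone → Myers transposition and singlet-oxygen ene on the five-membered ring → seven-membered ring by RCM → 9α-oxygen and exocyclic C10=C18 → side chain by lactone-enolate aldol → C13 reduction, C19 deoxygenation, acetates, desilylation.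
3. Enabling feature: O6 and the C19 methyl are 1,4-related through C7–C11, so they can be tied as a cis-fused γ-butyrolactone (O6–C19(=O)–C11–C7–C6) on the seven-membered ring. This makes C11 an enolate carbon on the convex α face of the bowl formed by the two carbocycles and the lactone.
4. Temporary devices: lactone ring and C19 carbonyl (removed in steps 20 and 23), 1,3-dithiane at C13 (step 19), 3β-silyloxy group on the five-membered ring (steps 8 and 9).
5. Stereochemistry: C1 is bought with (S)-carvone; the C3 oxygen of cis-carveol relays to C5 (suprafacial H delivery) and then C4 (α-face ene); C6 by Zn–ProPhenol catalysis; C7 from C6; C9 by α-face epoxidation; C11 and C12 together in the key aldol; C13 by Felkin–Anh reduction.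

Key step: step 17

Locants used in the names: C1–C5 five-membered ring (C1 bears C10, C4 bears methyl C17, C5 bears C6); C6–C10 complete the seven-membered ring (C18 is the exocyclic carbon on C10); side chain C11(C19)–C12–C13–C14=C15(C16)(C20). α is the face of H-1 and H-5, β the opposite face.

Assumption: (R,R)-ProPhenol/Me2Zn delivers the alkynyl group to the Re face of enal 6; if a model enal shows the opposite sense, the (S,S)-ligand is used.

**Route**

Step 1
Reactants: 1 (S)-(+)-carvone
Product: 2 (+)-cis-carveol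
Conditions: NaBH4, CeCl3·7H2O, MeOH, −78 to 0 °C
Reagents that add atoms: none
Why: Luche 1,2-reduction; axial hydride delivery on the carvone half-chair should give the cis allylic alcohol (OH cis to isopropenyl), the relationship later used to place H-5.

Step 2
Reactants: 2 (+)-cis-carveol
Product: 3 cis-carveol TBS ether
Conditions: TBSCl, imidazole, DMF, rt
Reagents that add atoms: tert-butyl(chloro)dimethylsilane CC(C)(C)[Si](C)(C)Cl
Why: Standard silylation of the secondary allylic alcohol so that the oxygen survives ozonolysis, aldol and organometallic steps.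

Step 3
Reactants: 3 cis-carveol TBS ether
Product: 5 keto aldehyde, via secondary ozonide 4 (not isolated)
Conditions: O3, CH2Cl2, −78 °C (Sudan Red 7B end point); Me2S, −78 °C to rt
Reagents that add atoms: ozone [O-][O+]=O
Why: Ozonolysis (Criegee mechanism) should be selective for the electron-richer trisubstituted ring alkene over the 1,1-disubstituted isopropenyl group when stopped at the indicator end point, and Me2S reduces the ozonide without touching the stereocentres.

Step 4
Reactants: 5 keto aldehyde
Product: 6 cyclopentene carbaldehyde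
Conditions: Bn2NH·TFA (20 mol %), benzene, 50 °C
Reagents that add atoms: none
Why: Amine-salt-catalysed intramolecular aldol condensation (5-enolexo): the aldehyde enamine adds to the methyl ketone and dehydration gives the tetrasubstituted enal; no new stereocentre is formed.

Step 5
Reactants: 6 cyclopentene carbaldehyde
Product: 7 γ-hydroxy ynoate
Conditions: methyl propiolate, Me2Zn, (R,R)-ProPhenol (20 mol %), Ph3P=O (40 mol %), toluene, 4 °C; aq. NH4Cl
Reagents that add atoms: methyl propiolate C#CC(=O)OC
Why: Trost dinuclear zinc–ProPhenol alkynylation of an enal; the catalyst delivers the zinc propiolate to the Re face of the aldehyde and so sets C6.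

Step 6
Reactants: 7 γ-hydroxy ynoate
Product: 9 allyl butenolide, via Z-hydroxy dienoate 8 (not isolated)
Conditions: allylmagnesium bromide/CuBr·SMe2 (2.3 equiv each), THF, −78 °C; aq. NH4Cl; PPTS (cat.), CH2Cl2, rt
Reagents that add atoms: allylmagnesium bromide C=CC[Mg]Br
Why: Syn-carbocupration of the ynoate places allyl on C7 cis to the new C11–H, so the ester is cis to the C6 carbinol and lactonises (classical γ-hydroxy ynoate route to β-substituted butenolides).

Step 7
Reactants: 9 allyl butenolide
Product: 11 cis-lactone, via silyl ketene acetal 10 (not isolated)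
Conditions: [(Ph3P)CuH]6 (5 mol %), PhMe2SiH (1.5 equiv), toluene, 0 °C to rt; aq. NH4Cl
Reagents that add atoms: none
Why: Copper hydride conjugate reduction (Stryker/Lipshutz) is selective for the conjugated C7=C11 bond, and hydride should add to C7 anti to the C6 ring substituent, giving the cis-β,γ-disubstituted lactone after hydrolysis of the silyl ketene acetal.

Step 8
Reactants: 11 cis-lactone
Product: 12 lactone 3β-alcohol
Conditions: TBAF, AcOH (1:1), THF, 0 °C to rt
Reagents that add atoms: none
Why: Buffered fluoride desilylation frees the 3β-hydroxyl without opening the lactone.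

Step 9
Reactants: 12 lactone 3β-alcohol
Product: 15 cyclopent-3-ene lactone, via sulfonylhydrazide 13 (not isolated), via allylic diazene 14 (not isolated)
Conditions: PPh3, DEAD, N-methylmorpholine, −30 °C; 2-nitrobenzenesulfonylhydrazide; then rt
Reagents that add atoms: none
Why: Myers reductive 1,3-transposition: Mitsunobu displacement by NBSH inverts C3, loss of sulfinic acid gives the α-diazene, and its retro-ene loss of N2 transfers hydrogen to C5 on the same (α) face while the alkene moves to C3=C4, so H-5 ends cis to H-1.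

Step 10
Reactants: 15 cyclopent-3-ene lactone
Product: 17 tertiary allylic alcohol, via allylic hydroperoxide 16 (not isolated)
Conditions: O2, tetraphenylporphyrin (1 mol %), hν, CH2Cl2, −20 °C; PPh3
Reagents that add atoms: dioxygen O=O
Why: Schenck ene reaction: singlet oxygen should attack the only trisubstituted alkene from the α face (anti to the C6 and C10 substituents), bond to C4 and abstract H-2α, giving after phosphine reduction the 4α-alcohol with C2=C3.

Step 11
Reactants: 17 tertiary allylic alcohol
Product: 18 4-O-TES ether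
Conditions: TESOTf, 2,6-lutidine, CH2Cl2, −78 °C
Reagents that add atoms: triethylsilyl triflate CC[Si](CC)(CC)OS(=O)(=O)C(F)(F)F
Why: Silylation of the tertiary allylic alcohol prevents hydroxyl-directed epoxidation of C2=C3 in step 13.

Step 12
Reactants: 18 4-O-TES ether
Product: 19 tricyclic lactone
Conditions: Grubbs II (5 mol %), CH2Cl2 (2 mM), 40 °C
Reagents that add atoms: none
Why: Ring-closing metathesis between the isopropenyl and allyl groups, held cis on the cyclopentene and on the lactone, closes the seven-membered ring with a trisubstituted C9=C10 bond (the type used for guaiane cycloheptenes).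

Step 13
Reactants: 19 tricyclic lactone
Product: 20 9α,10α-epoxide
Conditions: mCPBA, NaHCO3, CH2Cl2, −20 °C
Reagents that add atoms: 3-chloroperbenzoic acid OOC(=O)c1cccc(Cl)c1
Why: Prilezhaev epoxidation should occur at the trisubstituted C9=C10 bond (more nucleophilic than C2=C3 next to the silyl ether) and on the convex α face, which fixes C9.

Step 14
Reactants: 20 9α,10α-epoxide
Product: 21 core lactone
Conditions: TBSOTf, DBU, toluene, −78 to 0 °C
Reagents that add atoms: tert-butyldimethylsilyl triflate CC(C)(C)[Si](C)(C)OS(=O)(=O)C(F)(F)F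
Why: Noyori-type silyl triflate/amidine isomerisation of an epoxide to an allylic silyl ether: O-silylation, ionisation at tertiary C10 and loss of a C18 proton give the exocyclic alkene, while the untouched C9–O bond keeps the α configuration.

Step 15
Reactants: 22 3-methylbut-2-enal
Product: 23 alkenyl dithiane
Conditions: propane-1,3-dithiol, BF3·OEt2 (10 mol %), CH2Cl2, −20 °C
Reagents that add atoms: propane-1,3-dithiol SCCCS
Why: Lewis-acid dithioacetalisation of the enal carbonyl (1,2-addition is favoured at the β,β-disubstituted enal).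

Step 16
Reactants: 23 alkenyl dithiane
Product: 25 dithiane aldehyde, via lithiated dithiane 24 (not isolated)
Conditions: n-BuLi, THF, −78 to −30 °C; DMF, −78 °C; aq. NH4Cl
Reagents that add atoms: N,N-dimethylformamide CN(C)C=O
Why: Corey–Seebach umpolung: the dithiane anion is formylated at C2 because the γ-terminus is blocked by two methyl groups.

Step 17
Reactants: 21 core lactone; 25 dithiane aldehyde
Product: 27 aldol adduct, via lithium enolate 26 (not isolated)
Conditions: LDA (1.1 equiv), THF, −78 °C; 25 (1.3 equiv), −78 °C; aq. NH4Cl at −78 °C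
Reagents that add atoms: none
Why: Deprotonation at C11 (the only enolisable carbon; aldehyde 25 has no α-hydrogen) gives lithium enolate 26, whose geometry is fixed as E(O) by the lactone ring, and it adds to the aldehyde through a closed Zimmerman–Traxler chair; the closest known reaction type is the anti-selective aldol addition of cis-fused γ-butyrolactone lithium enolates. No ring is closed. C11 is set by approach of the aldehyde to the convex α face of the bowl (both carbocycles are folded onto the β face of the lactone and C8 blocks that side), which puts C12 on the α face of the lactone. C12 is set by the chair in which the bulky dithianyl group sits equatorial, which for an E-enolate gives the 11,12-anti aldol (C7 and OH anti along C19–C11–C12–C13) required by the target. The step needs facial and simple (anti/syn) diastereoselection and freedom from double stereodifferentiation: the cis ring fusion secures the first, the ring-locked enolate geometry the second, and the achiral dithiane-masked C13 carbonyl the third. The helpers are removed later: the dithiane in step 19, the lactone ring and the C19 carbonyl in steps 20 and 23.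

Step 18
Reactants: 27 aldol adduct
Product: 28 12-O-TES ether
Conditions: TESOTf, 2,6-lutidine, CH2Cl2, −78 to 0 °C
Reagents that add atoms: triethylsilyl triflate CC[Si](CC)(CC)OS(=O)(=O)C(F)(F)F
Why: Silylation gives a bulky, non-chelating α-oxygen substituent needed for Felkin–Anh control in step 20.

Step 19
Reactants: 28 12-O-TES ether
Product: 29 13-enone
Conditions: MeI, CaCO3, MeCN/H2O (9:1), 45 °C
Reagents that add atoms: water O
Why: Alkylative (S-methylation) hydrolysis of the dithiane under neutral buffered conditions unmasks the C13 ketone without enolising C12.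

Step 20
Reactants: 29 13-enone
Product: 32 lactol bis-acetate, via C13 lithium alkoxide 30 (not isolated), via aluminium lactolate 31 (not isolated)
Conditions: L-Selectride (1.2 equiv), THF, −78 °C; DIBAL-H (2.5 equiv), −78 °C; pyridine, DMAP, Ac2O, −78 to 0 °C
Reagents that add atoms: acetic anhydride CC(=O)OC(C)=O
Why: L-Selectride should reduce the β,β-disubstituted enone 1,2 under polar Felkin–Anh control by the 12-silyloxy group (12,13-syn, 13S), DIBAL-H then takes the lactone to the aluminium lactolate, and Rychnovsky in situ acetylation traps both alkoxides so that the lactol cannot open or migrate to O13.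

Step 21
Reactants: 32 lactol bis-acetate
Product: 33 12-alcohol
Conditions: HF·pyridine, pyridine, THF, 0 °C
Reagents that add atoms: none
Why: Buffered HF·pyridine cleaves the triethylsilyl ethers (O12 and O4) selectively in the presence of the secondary TBS ether.

Step 22
Reactants: 33 12-alcohol
Product: 34 lactol triacetate
Conditions: Ac2O, pyridine, DMAP (10 mol %), CH2Cl2, 0 °C
Reagents that add atoms: acetic anhydride CC(=O)OC(C)=O
Why: Acetylation of the secondary 12-alcohol; the tertiary 4-alcohol should not react under these mild conditions.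

Step 23
Reactants: 34 lactol triacetate
Product: 36 9-O-TBS target, via tosylhydrazone 35 (not isolated)
Conditions: TsNHNH2, AcOH (cat.), THF, 45 °C; catecholborane, CHCl3, 0 °C; NaOAc·3H2O, 60 °C
Reagents that add atoms: none
Why: The lactol acetate is a masked C19 aldehyde: tosylhydrazone formation releases O6, and Kabalka reduction (catecholborane, then acetate-induced loss of sulfinate and N2) converts C19 into the methyl group without touching the acetates.

Step 24
Reactants: 36 9-O-TBS target
Product: 37 target CNP0269663.2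
Conditions: HF·pyridine, THF, 0 °C to rt
Reagents that add atoms: none
Why: Fluoride cleavage of the remaining TBS ether under conditions that leave the acetates and the tertiary allylic alcohol intact.

**Compound list**

1 | (S)-(+)-carvone, (5S)-2-methyl-5-(prop-1-en-2-yl)cyclohex-2-en-1-one | CC1=CC[C@@H](CC1=O)C(C)=C | starting material
2 | (+)-cis-carveol, (1S,5S)-2-methyl-5-(prop-1-en-2-yl)cyclohex-2-en-1-ol | CC1=CC[C@@H](C[C@@H]1O)C(C)=C | intermediate
3 | TBS ether of 2 | CC1=CC[C@@H](C[C@@H]1O[Si](C)(C)C(C)(C)C)C(C)=C | intermediate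
4 | secondary ozonide (1,2,4-trioxolane) across the former ring C=C of 3 | CC12OOC(O1)C[C@H](C(C)=C)C[C@@H]2O[Si](C)(C)C(C)(C)C | intermediate
5 | (3R,5S)-5-[tert-butyl(dimethyl)silyl]oxy-6-oxo-3-(prop-1-en-2-yl)heptanal | CC(=C)[C@@H](CC=O)C[C@H](O[Si](C)(C)C(C)(C)C)C(C)=O | intermediate
6 | (3S,5S)-3-[tert-butyl(dimethyl)silyl]oxy-2-methyl-5-(prop-1-en-2-yl)cyclopent-1-ene-1-carbaldehyde (C6 aldehyde; 3β-OTBS, 1β-isopropenyl in skeleton locants) | CC(=C)[C@@H]1C[C@H](O[Si](C)(C)C(C)(C)C)C(C)=C1C=O | intermediate
7 | methyl (4R)-4-hydroxy-4-(cyclopentenyl)but-2-ynoate: 6 with C6 as carbinol bearing C≡C–CO2Me | CC(=C)[C@@H]1C[C@H](O[Si](C)(C)C(C)(C)C)C(C)=C1[C@H](O)C#CC(=O)OC | intermediate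
8 | (Z)-γ-hydroxy dienoate from syn-allylcupration of 7 (allyl on C7, ester cis to C6) | CC(=C)[C@@H]1C[C@H](O[Si](C)(C)C(C)(C)C)C(C)=C1[C@H](O)/C(CC=C)=C\C(=O)OC | intermediate
9 | butenolide O6–C19(=O)–C11H=C7(allyl)–C6 on the cyclopentene of 6 | CC(=C)[C@@H]1C[C@H](O[Si](C)(C)C(C)(C)C)C(C)=C1[C@@H]2OC(=O)C=C2CC=C | intermediate
10 | dimethylphenylsilyl ketene acetal of 11 | CC(=C)[C@@H]1C[C@H](O[Si](C)(C)C(C)(C)C)C(C)=C1[C@@H]2OC(O[Si](C)(C)c3ccccc3)=C[C@@H]2CC=C | intermediate
11 | cis-β,γ-disubstituted γ-lactone (7β-allyl, H-6 and H-7 cis), 3β-OTBS, C4=C5 | CC(=C)[C@@H]1C[C@H](O[Si](C)(C)C(C)(C)C)C(C)=C1[C@@H]2OC(=O)C[C@@H]2CC=C | intermediate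
12 | 11 with free 3β-hydroxyl | CC(=C)[C@@H]1C[C@H](O)C(C)=C1[C@@H]2OC(=O)C[C@@H]2CC=C | intermediate
13 | N-(2-nitrobenzenesulfonyl)-N-alkylhydrazine, nitrogen on the α face of C3 | CC(=C)[C@@H]1C[C@@H](N(N)S(=O)(=O)c3ccccc3[N+](=O)[O-])C(C)=C1[C@@H]2OC(=O)C[C@@H]2CC=C | intermediate
14 | 3α-monoalkyl diazene | CC(=C)[C@@H]1C[C@@H](N=N)C(C)=C1[C@@H]2OC(=O)C[C@@H]2CC=C | intermediate
15 | lactone with C3=C4, 5α-H, 1β-isopropenyl, 7β-allyl | CC(=C)[C@@H]1CC=C(C)[C@@H]1[C@@H]2OC(=O)C[C@@H]2CC=C | intermediate
16 | 4α-hydroperoxide with C2=C3 | CC(=C)[C@@H]1C=C[C@@](C)(OO)[C@@H]1[C@@H]2OC(=O)C[C@@H]2CC=C | intermediate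
17 | 4α-hydroxy-4β-methyl cyclopent-2-ene lactone | CC(=C)[C@@H]1C=C[C@@](C)(O)[C@@H]1[C@@H]2OC(=O)C[C@@H]2CC=C | intermediate
18 | 4α-O-triethylsilyl ether of 17 | CC(=C)[C@@H]1C=C[C@@](C)(O[Si](CC)(CC)CC)[C@@H]1[C@@H]2OC(=O)C[C@@H]2CC=C | intermediate
19 | tricyclic 6,19-lactone with C9=C10 (C18 methyl), 4α-OTES, all of H-1, H-5, H-6, H-7 α | CC1=CC[C@H]3CC(=O)O[C@H]3[C@@H]2[C@H]1C=C[C@@]2(C)O[Si](CC)(CC)CC | intermediate
20 | 9α,10α-epoxide of 19 | C[C@@]12O[C@@H]1C[C@H]3CC(=O)O[C@H]3[C@@H]4[C@H]2C=C[C@@]4(C)O[Si](CC)(CC)CC | intermediate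
21 | core lactone: 9α-OTBS, exocyclic C10=C18, 4α-OTES, cis-fused 6,19-lactone | C=C1[C@H](O[Si](C)(C)C(C)(C)C)C[C@H]3CC(=O)O[C@H]3[C@@H]2[C@H]1C=C[C@@]2(C)O[Si](CC)(CC)CC | intermediate
22 | 3-methylbut-2-enal | CC(C)=CC=O | starting material
23 | 2-(2-methylprop-1-en-1-yl)-1,3-dithiane | CC(C)=CC1SCCCS1 | intermediate
24 | 2-lithio-2-(2-methylprop-1-en-1-yl)-1,3-dithiane | [Li]C1(C=C(C)C)SCCCS1 | intermediate
25 | 2-(2-methylprop-1-en-1-yl)-1,3-dithiane-2-carbaldehyde | O=CC1(C=C(C)C)SCCCS1 | intermediate
26 | lithium enolate of 21 (C11=C19–OLi) | C=C1[C@H](O[Si](C)(C)C(C)(C)C)C[C@H]3C=C(O[Li])O[C@H]3[C@@H]2[C@H]1C=C[C@@]2(C)O[Si](CC)(CC)CC | intermediate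
27 | aldol adduct: 21 with C11 bearing the C12 carbinol (11,12-anti) attached to dithiane carbon C13 | C=C1[C@H](O[Si](C)(C)C(C)(C)C)C[C@H]3[C@H]([C@H](O)C4(C=C(C)C)SCCCS4)C(=O)O[C@H]3[C@@H]2[C@H]1C=C[C@@]2(C)O[Si](CC)(CC)CC | intermediate
28 | 12-O-triethylsilyl ether of 27 | C=C1[C@H](O[Si](C)(C)C(C)(C)C)C[C@H]3[C@H]([C@H](O[Si](CC)(CC)CC)C4(C=C(C)C)SCCCS4)C(=O)O[C@H]3[C@@H]2[C@H]1C=C[C@@]2(C)O[Si](CC)(CC)CC | intermediate
29 | 13-ketone (enone C13(=O)–C14=C15) with 12-OTES and intact lactone | C=C1[C@H](O[Si](C)(C)C(C)(C)C)C[C@H]3[C@H]([C@H](O[Si](CC)(CC)CC)C(=O)C=C(C)C)C(=O)O[C@H]3[C@@H]2[C@H]1C=C[C@@]2(C)O[Si](CC)(CC)CC | intermediate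
30 | lithium (13S)-alkoxide from reduction of 29, lactone intact | C=C1[C@H](O[Si](C)(C)C(C)(C)C)C[C@H]3[C@H]([C@H](O[Si](CC)(CC)CC)[C@H](C=C(C)C)O[Li])C(=O)O[C@H]3[C@@H]2[C@H]1C=C[C@@]2(C)O[Si](CC)(CC)CC | intermediate
31 | diisobutylaluminium C19 lactolate of 30 | C=C1[C@H](O[Si](C)(C)C(C)(C)C)C[C@H]3[C@H]([C@H](O[Si](CC)(CC)CC)[C@H](C=C(C)C)O[Li])C(O[Al](CC(C)C)CC(C)C)O[C@H]3[C@@H]2[C@H]1C=C[C@@]2(C)O[Si](CC)(CC)CC | intermediate
32 | 13-acetate and C19 lactol acetate (anomeric mixture), 12-OTES, 4-OTES, 9-OTBS | C=C1[C@H](O[Si](C)(C)C(C)(C)C)C[C@H]3[C@H]([C@H](O[Si](CC)(CC)CC)[C@H](C=C(C)C)OC(C)=O)C(OC(C)=O)O[C@H]3[C@@H]2[C@H]1C=C[C@@]2(C)O[Si](CC)(CC)CC | intermediate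
33 | 32 with free 12-OH and 4-OH | C=C1[C@H](O[Si](C)(C)C(C)(C)C)C[C@H]3[C@H]([C@H](O)[C@H](C=C(C)C)OC(C)=O)C(OC(C)=O)O[C@H]3[C@@H]2[C@H]1C=C[C@@]2(C)O | intermediate
34 | 12,13-diacetate and C19 lactol acetate, 9-OTBS, free 4-OH | C=C1[C@H](O[Si](C)(C)C(C)(C)C)C[C@H]3[C@H]([C@H](OC(C)=O)[C@H](C=C(C)C)OC(C)=O)C(OC(C)=O)O[C@H]3[C@@H]2[C@H]1C=C[C@@]2(C)O | intermediate
35 | C19 tosylhydrazone with free 6β-OH | C=C1[C@H](O[Si](C)(C)C(C)(C)C)C[C@@H]([C@@H](C=NNS(=O)(=O)c3ccc(C)cc3)[C@H](OC(C)=O)[C@H](C=C(C)C)OC(C)=O)[C@@H](O)[C@@H]2[C@H]1C=C[C@@]2(C)O | intermediate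
36 | 9-O-TBS ether of the target | C=C1[C@H](O[Si](C)(C)C(C)(C)C)C[C@@H]([C@@H](C)[C@H](OC(C)=O)[C@H](C=C(C)C)OC(C)=O)[C@@H](O)[C@@H]2[C@H]1C=C[C@@]2(C)O | intermediate
37 | CNP0269663.2 (4α,6β,9α-trihydroxy-12,13-diacetoxy hydroazulene diterpenoid) | C=C1[C@H](O)C[C@@H]([C@@H](C)[C@H](OC(C)=O)[C@H](C=C(C)C)OC(C)=O)[C@@H](O)[C@@H]2[C@H]1C=C[C@@]2(C)O | target

**Step count and risks**

Total step count: 24. Longest linear sequence: 22 steps (steps 1–14 and 17–24); steps 15 and 16 form the side-chain branch.

The three steps most likely to fail: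

Step 10 (singlet-oxygen ene). What may go wrong is loss of regiocontrol in the hydrogen abstraction (from the C17 methyl, giving an exocyclic alkene and a secondary hydroperoxide) or competing ene reaction at the isopropenyl group. Fallback: the oxygen is placed through an epoxide. From 15, mCPBA (1 equiv, −20 °C) should epoxidise the trisubstituted C3=C4 bond from the α face to the 3α,4α-epoxide F1. Sodium phenylselenide (PhSeSePh, NaBH4, EtOH) opens it at the secondary C3 with inversion to the 3β-phenylselanyl 4α-alcohol F2. Oxidation with H2O2/pyridine and syn-elimination of the selenoxide toward C2 (C4 carries no hydrogen) returns to the route at 17 (Sharpless epoxide-to-allylic-alcohol transposition).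

Step 14 (epoxide to allylic silyl ether). What may go wrong is a pinacol-type hydride shift from C9 to the C10 cation (C9 ketone) or elimination toward C1 (endocyclic C1=C10 alkene). Fallback: the isomerisation is done with an aluminium amide instead of a silyl cation. From 20, Et2Al(TMP) (LiTMP and Et2AlCl, toluene, 0 °C) removes a C18 proton through a cyclic syn transition state and gives the 9α-allylic alcohol F3. TBSCl and imidazole then return to the route at 21.

Step 17 (key aldol). What may go wrong is slow or reversible addition to the hindered aldehyde (retro-aldol) or leakage through a boat transition state to the 11,12-syn isomer. Fallback: the bond is made by acylation and the carbinol by reduction. Lithiated dithiane 24 (from 23) is quenched with methyl chloroformate to the dithiane methyl ester F4. Enolate 26 (from 21 with 2 equiv LDA) undergoes crossed Claisen condensation with F4 to the β-keto lactone F5, whose C11 is epimerisable and should settle with the acyl group on the convex α face. Non-chelating Felkin–Anh reduction (LiEt3BH, CeCl3, THF, −78 °C) should give the 11,12-anti alcohol and return to the route at 27.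

Further compounds
F1 | step 10 | 3α,4α-epoxide of lactone 15 | CC(=C)[C@@H]1C[C@H]3O[C@@]3(C)[C@@H]1[C@@H]2OC(=O)C[C@@H]2CC=C
F2 | step 10 | 3β-phenylselanyl 4α-hydroxy lactone | CC(=C)[C@@H]1C[C@H]([Se]c3ccccc3)[C@@](C)(O)[C@@H]1[C@@H]2OC(=O)C[C@@H]2CC=C
F3 | step 14 | 9α-hydroxy lactone with exocyclic C10=C18 and 4α-OTES | C=C1[C@H](O)C[C@H]3CC(=O)O[C@H]3[C@@H]2[C@H]1C=C[C@@]2(C)O[Si](CC)(CC)CC
F4 | step 17 | methyl 2-(2-methylprop-1-en-1-yl)-1,3-dithiane-2-carboxylate | COC(=O)C1(C=C(C)C)SCCCS1
F5 | step 17 | C12 β-keto lactone (C11 acylated core lactone) | C=C1[C@H](O[Si](C)(C)C(C)(C)C)C[C@H]3[C@H](C(=O)C4(C=C(C)C)SCCCS4)C(=O)O[C@H]3[C@@H]2[C@H]1C=C[C@@]2(C)O[Si](CC)(CC)CC
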